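**Numbering used.** Benzofuran-2-one numbering: lactone O1, C2 (carbonyl), C3 (carries the exocyclic methylene), C3a, C4, C5, C6, C7, C7a. The side chain on C5 is C1′ (methine with a methyl group) to C4′ (CH2OH). Ring A is the cyclohexene, ring B the lactone.

## Analysis of the target

Target 32 is a cis-fused 3-methylidene-3a,4,7,7a-tetrahydro-1-benzofuran-2(3H)-one. Ring B is an α-methylene-γ-butyrolactone and ring A a cyclohexene whose C5=C6 double bond is tetrasubstituted (side chain on C5, methyl on C6). Ring A carries three contiguous stereocentres, C7a (R), C3a (R) and C4 (S): the lactone oxygen on C7a and C3 on C3a are cis, and the acyloxy group on C4 is trans to C3. A fourth centre, C1′ (S), is separated from the ring centres by the sp2 carbon C5, and a fifth, epimerisable one (R) sits α to the carbonyl of the 2-methylbutanoate. The sensitive groups are the methylene lactone (a conjugate acceptor), the allylic C4 ester, the C5=C6 bond (which can slip into conjugation whenever C7a is a carbonyl) and the free primary alcohol. The C4 and C7a oxygens are both γ to C2, so acyl migration and closure of the lactone onto the wrong oxygen are possible. The difficulties are therefore the position of the tetrasubstituted olefin, the choice between the two γ-oxygens, and the remote centre C1′. The strategy rests on the substitution pattern of ring A: oxygen on C7a and C4, carbon on C3a and C5, methyl on C6. This is the pattern of a 2-methyl-para-quinone monoketal, with C7a as ketal carbon, C5 as carbonyl, C6=C7 as the methylated enone and C4=C3a as the unsubstituted enone whose β-carbon is C3a.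

## Retrosynthetic reasoning

**C4′–O–Si and the C4 ester.** Target 32 is traced to silyl ether 31, and 31 to alcohol 29 and acid 30 by cutting the ester C–O bond. The acyl group is put on late because it would not survive the hydride and organolithium steps and could migrate onto a neighbouring enolate oxygen. Acid 30 brings its stereocentre from the chiral pool, so the forward acylation only has to avoid epimerising it.

**Lactone C2–O1.** Alcohol 29 comes from acetal ether 28, and 28 from diol 25 by cutting the acyl C–O bond of the lactone and lowering C2 to the alcohol level. The gain is that C2, C3 and the exocyclic methylene are already in place as a 2-substituted allylic alcohol, so no late α-methylenation is needed. In 25 only the C7a hydroxyl is free and the C4 oxygen is masked, so the ring can close in one direction only. The forward step has to oxidise a primary allylic alcohol in the presence of a secondary one.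

**C7a–H and the C7a carbonyl.** Diol 25 comes from silyl ether 24, 24 from ketone 23, and 23 from dimethyl ketal 22. The ketal is the original ketal carbon of the aromatic-derived ring, so it costs nothing to carry. The forward reduction must deliver hydride to the face opposite the C3a substituent.

**C5–C1′.** Ketal 22 is cut between the ring sp2 carbon and the side-chain stereocentre into alkenylstannane 12 and secondary boronic ester 19. This cut removes the one stereocentre that the ring cannot control and lets it be made separately. The forward union must be stereospecific at C1′, which a boron ate 1,2-shift with retention provides. Boronate 19 is cut at C1′–C2′ into ethyl ester 16 and primary boronate 15, and 15 is traced through allyl ether 14 to allyl alcohol 13.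

**C5–Sn and the position of the olefin.** Stannane 12 comes from enol triflate 11, and 11 from enone 9 by removing a hydride from C7 and the sulfonyl group from oxygen. This is where the C6=C7 enone of the quinone ketal becomes the C5=C6 olefin of the target. The forward step has to add hydride at C7 and trap the resulting enolate on oxygen, which fixes the double bond regiospecifically.

**C4–O.** Enone 9 comes from alcohol 8, and 8 from ketone 6 by cutting the C4–O bond. C4 is the only enolisable position of 6, so the site is unambiguous. The forward oxidation must take place anti to the substituent on C3a.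

**C3a–C3 (the key disconnection).** Ketone 6 is cut between C3a and C3 into the achiral dienone ketal 2 and alkenyl boronate 5. This is the only bond whose formation has to create absolute configuration; every other ring centre is relayed from it. The forward reaction must choose one of two enones and one of two faces.

**Starting materials.** Dienone 2 comes in one oxidation from phenol 1. Boronate 5 comes from bromide 4, which comes from alcohol 3.

## Alternatives that were turned down

**Alternative 1:** The C5=C6 double bond is disconnected. In the forward key step a second-generation Hoveyda–Grubbs catalyst would join the 2-methylallyl arm on C7a and the methylidene on C5 of the monocyclic lactone diene A2 and give A1, the tert-butyldimethylsilyl ether of 32. In its favour, A1 is one desilylation from the target, the position of the olefin is fixed by the ring closure, and no ketone ever sits at C7a. On the last two points it is stronger than the chosen route, where the olefin is placed by enolate trapping and must pass a β,γ-unsaturated ketone stage. Against it, the closure must make a tetrasubstituted olefin from two 1,1-disubstituted ones, the hardest class of ring-closing metathesis. The C5 methylidene is flanked by two stereocentres (C4 and C1′). The methylene lactone in A2 is a third 1,1-disubstituted olefin and could close a five-membered carbocycle with the methylallyl arm instead. All of C7a, C3a, C4 and C1′ would also have to be set on an open chain or a small lactone with no ring to relay them. The chosen route takes ring A ready-made from an arene and spends its single catalytic asymmetric step on one centre.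

**Alternative 2:** The C4–O bond is disconnected last. An engineered cytochrome P450 monooxygenase would hydroxylate the C4 methylene of the 4-deoxy lactone A4 on the face opposite ring B and give A3. It is stronger on step economy: no oxygen has to be carried and protected at C4, which removes the acetal ether and the lactonisation-selectivity problem of the chosen route. Against it, A4 offers the enzyme several competing sites: C7 (the other allylic methylene), the C6 methyl, the allylic C1′–H, and two olefins open to epoxidation. The methylene lactone can alkylate protein nucleophiles. The step depends on a catalyst that must first be evolved for this substrate. The chosen route forms the C4–O bond from an enolate that can exist at one position only, with the face set by the neighbouring substituent and reagents that can be bought.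

**Alternative 3:** The C5–C1′ bond is disconnected as the central event. The alkenyllithium from iodide A6 would add to the secondary boronic ester (the same compound as 19), and iodine with methoxide would trigger the 1,2-shift and elimination to give A5 with retention at C1′. This is the bond construction used in step 12 of the chosen route, and in A6 it is likely to be the more robust version: the lithium reagent comes from an iodide by direct exchange, and the ring carries no second olefin during the iodination. Against it as the organising idea, the key step creates no ring stereocentre, so A6 needs its own asymmetric synthesis. C3 is carried in A5 as a saturated two-carbon arm, so the steps after the union must include oxidation to the acid, lactonisation and α-methylenation as well as the acylation. The chosen route keeps the same union as a supporting step, brings in C2, C3 and the methylene in one piece, and derives all ring stereochemistry from one catalytic event.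

Key step: step 4

Assumption: ethyl 2,4,6-triisopropylbenzoate (16) is treated as purchasable, and the sense of induction of the diene ligand (step 4) and of (+)-sparteine (step 11) is taken from the accepted models; the antipodal ligand or diamine would be used if correlation showed the opposite sense.

## Route

**Step 1**
Reactants: 1 4-methoxy-2-methylphenol
Product: 2 4,4-dimethoxy-2-methylcyclohexa-2,5-dien-1-one
Conditions: PhI(OAc)2, MeOH, 0 to 23 °C
Reagents that add atoms: methanol, CO
Why: Oxidative dearomatisation of a para-methoxyphenol by the iodine diacetate; methanol traps the cationic intermediate at C4 to give the quinone monoketal, and no stereocentre is formed.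

**Step 2**
Reactants: 3 2-bromoprop-2-en-1-ol
Product: 4 [(2-bromoprop-2-en-1-yl)oxy](tert-butyl)dimethylsilane
Conditions: TBSCl, imidazole, CH2Cl2, 0 to 23 °C
Reagents that add atoms: tert-butyldimethylsilyl chloride, CC(C)(C)[Si](C)(C)Cl
Why: Standard silylation of a primary allylic alcohol; the silyloxy group is later a poor leaving group for β-oxygen elimination.

**Step 3**
Reactants: 4 [(2-bromoprop-2-en-1-yl)oxy](tert-butyl)dimethylsilane
Product: 5 tert-butyldimethyl{[2-(4,4,5,5-tetramethyl-1,3,2-dioxaborolan-2-yl)prop-2-en-1-yl]oxy}silane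
Conditions: B2pin2, PdCl2(PPh3)2 (3 mol %), PPh3 (6 mol %), KOPh, toluene, 50 °C
Reagents that add atoms: bis(pinacolato)diboron, CC1(C)OB(OC1(C)C)B1OC(C)(C)C(C)(C)O1
Why: Miyaura borylation of an alkenyl bromide (oxidative addition to zerovalent palladium, phenoxide-assisted transmetalation, reductive elimination); KOPh is used because acetate bases favour Suzuki homocoupling. The palladium route avoids the 2-lithioallyl silyl ether, which would undergo O-to-C silyl migration.

**Step 4**
Reactants: 2 4,4-dimethoxy-2-methylcyclohexa-2,5-dien-1-one; 5 tert-butyldimethyl{[2-(4,4,5,5-tetramethyl-1,3,2-dioxaborolan-2-yl)prop-2-en-1-yl]oxy}silane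
Product: 6 (5R)-5-[3-(tert-butyldimethylsilyloxy)prop-1-en-2-yl]-4,4-dimethoxy-2-methylcyclohex-2-en-1-one
Conditions: [RhCl(C2H4)2]2 (2.5 mol %), (1R,4R)-2,5-diphenylbicyclo[2.2.2]octa-2,5-diene (5.5 mol %), KOH (0.5 equiv, aq), 1,4-dioxane/H2O 10:1, 50 °C
Reagents that add atoms: none
Why: KOH converts the chloride precatalyst into a hydroxo complex of monovalent rhodium, to which the alkenyl group of 5 is transferred from boron; the alkenylrhodium species binds and inserts the unsubstituted C5=C6 double bond of 2, forming the C5–C bond (C3a–C3 of the target) and an oxa-π-allylrhodium enolate, which water protonates to release 6 and regenerate the hydroxo complex. The closest known reaction type is the rhodium/chiral diene-catalysed asymmetric 1,4-addition of alkenylboron reagents to cyclohexenones, cyclohexadienones and quinone monoketals (Hayashi–Miyaura reaction). No ring is closed. The single new stereocentre, C5, is controlled by the ligand: the phenyl group on the coordinated diene forces the enone to bind with its carbonyl side turned away, so one face of C5 is presented to the alkenyl group, and by the cyclohexenone model the (R,R) ligand should give 5R. Site selectivity between the two enones is needed and is secured by the C2 methyl group, since α-substituted enones bind and insert far more slowly; for the same reason the product should not react a second time. 1,4- over 1,2-addition is inherent to the rhodium enolate pathway, and the ketal and silyl ether are stable to the mildly basic aqueous medium. The alkenyl donor already carries C3, its methylene and C2 at the alcohol level, and its silyloxy group is a poor leaving group, which should disfavour β-oxygen elimination from the alkenylrhodium intermediate.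

**Step 5**
Reactants: 6 (5R)-5-[3-(tert-butyldimethylsilyloxy)prop-1-en-2-yl]-4,4-dimethoxy-2-methylcyclohex-2-en-1-one
Product: 8 (5S,6S)-5-[3-(tert-butyldimethylsilyloxy)prop-1-en-2-yl]-6-hydroxy-4,4-dimethoxy-2-methylcyclohex-2-en-1-one, via sodium enolate 7 (not isolated)
Conditions: NaN(SiMe3)2, THF, −78 °C; 2-(phenylsulfonyl)-3-phenyloxaziridine, −78 °C; NH4Cl aq
Reagents that add atoms: 2-(phenylsulfonyl)-3-phenyloxaziridine, O1N(S(=O)(=O)c2ccccc2)C1c1ccccc1
Why: Deprotonation can occur only at C6 because the γ-carbon is the quaternary ketal. Enolate hydroxylation with the N-sulfonyloxaziridine (Davis oxidation) should take place on the face opposite the neighbouring C5 alkenyl group, setting C6 trans to C5 (C4 of the target).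

**Step 6**
Reactants: 8 (5S,6S)-5-[3-(tert-butyldimethylsilyloxy)prop-1-en-2-yl]-6-hydroxy-4,4-dimethoxy-2-methylcyclohex-2-en-1-one
Product: 9 (5S,6S)-5-[3-(tert-butyldimethylsilyloxy)prop-1-en-2-yl]-4,4-dimethoxy-6-(methoxymethoxy)-2-methylcyclohex-2-en-1-one
Conditions: MOMCl, i-Pr2NEt, Bu4NI (cat.), CH2Cl2, 0 to 35 °C
Reagents that add atoms: chloromethyl methyl ether, COCCl
Why: O-Alkylation of the secondary alcohol under amine base. The acetal ether is chosen because it cannot leave from an enolate, cannot migrate to an adjacent carbanion as a silyl group would, and can chelate lithium in step 12.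

**Step 7**
Reactants: 9 (5S,6S)-5-[3-(tert-butyldimethylsilyloxy)prop-1-en-2-yl]-4,4-dimethoxy-6-(methoxymethoxy)-2-methylcyclohex-2-en-1-one
Product: 11 (5S,6S)-5-[3-(tert-butyldimethylsilyloxy)prop-1-en-2-yl]-4,4-dimethoxy-6-(methoxymethoxy)-2-methylcyclohex-1-en-1-yl trifluoromethanesulfonate, via lithium enolate 10 (not isolated)
Conditions: LiBH(s-Bu)3, THF, −78 °C; PhNTf2, −78 to 23 °C
Reagents that add atoms: N-phenylbis(trifluoromethanesulfonimide), FC(F)(F)S(=O)(=O)N(c1ccccc1)S(=O)(=O)C(F)(F)F
Why: Conjugate hydride addition to C3 of the α-methyl enone gives the tetrasubstituted enolate 10 regiospecifically, and O-sulfonylation (reductive enol triflation) fixes the double bond between C1 and C2, the future C5=C6. No stereocentre is touched.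

**Step 8**
Reactants: 11 (5S,6S)-5-[3-(tert-butyldimethylsilyloxy)prop-1-en-2-yl]-4,4-dimethoxy-6-(methoxymethoxy)-2-methylcyclohex-1-en-1-yl trifluoromethanesulfonate
Product: 12 {(5S,6S)-5-[3-(tert-butyldimethylsilyloxy)prop-1-en-2-yl]-4,4-dimethoxy-6-(methoxymethoxy)-2-methylcyclohex-1-en-1-yl}trimethylstannane
Conditions: Me3SnSnMe3, Pd(PPh3)4 (5 mol %), LiCl, THF, 65 °C
Reagents that add atoms: hexamethylditin, C[Sn](C)(C)[Sn](C)(C)C
Why: Palladium-catalysed stannylation of an enol triflate with a distannane (oxidative addition to zerovalent palladium, chloride exchange, tin transmetalation, reductive elimination) turns the C–O electrophile into a precursor of the alkenyllithium.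

**Step 9**
Reactants: 13 prop-2-en-1-ol
Product: 14 tert-butyl(diphenyl)(prop-2-en-1-yloxy)silane
Conditions: TBDPSCl, imidazole, CH2Cl2, 23 °C
Reagents that add atoms: tert-butyldiphenylsilyl chloride, CC(C)(C)[Si](Cl)(c1ccccc1)c1ccccc1
Why: Standard silylation; the tert-butyldiphenylsilyl ether must outlast the acid steps 13 and 15.

**Step 10**
Reactants: 14 tert-butyl(diphenyl)(prop-2-en-1-yloxy)silane
Product: 15 tert-butyl(diphenyl)[3-(4,4,5,5-tetramethyl-1,3,2-dioxaborolan-2-yl)propoxy]silane
Conditions: pinacolborane, [IrCl(cod)]2 (1.5 mol %), bis(diphenylphosphino)methane (3 mol %), CH2Cl2, 23 °C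
Reagents that add atoms: pinacolborane, CC1(C)OBOC1(C)C
Why: Iridium-catalysed hydroboration of a terminal alkene, which places boron on the terminal carbon.

**Step 11**
Reactants: 16 ethyl 2,4,6-triisopropylbenzoate; 15 tert-butyl(diphenyl)[3-(4,4,5,5-tetramethyl-1,3,2-dioxaborolan-2-yl)propoxy]silane
Product: 19 tert-butyl(diphenyl){[(4S)-4-(4,4,5,5-tetramethyl-1,3,2-dioxaborolan-2-yl)pentyl]oxy}silane, via lithiated benzoate 17 (not isolated), via boronate complex 18 (not isolated)
Conditions: s-BuLi, (+)-sparteine, Et2O, −78 °C, 5 h; 15, −78 °C, 1 h; then 35 °C, 16 h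
Reagents that add atoms: none
Why: Lithiation–borylation: sparteine-mediated deprotonation removes the pro-R hydrogen to give the configurationally stable carbenoid 17, and borylation proceeds with retention to 18. 1,2-Migration of the primary alkyl group with inversion at carbon then expels the hindered benzoate, which should give the (S)-boronate with the C1′ configuration of the target.

**Step 12**
Reactants: 12 {(5S,6S)-5-[3-(tert-butyldimethylsilyloxy)prop-1-en-2-yl]-4,4-dimethoxy-6-(methoxymethoxy)-2-methylcyclohex-1-en-1-yl}trimethylstannane; 19 tert-butyl(diphenyl){[(4S)-4-(4,4,5,5-tetramethyl-1,3,2-dioxaborolan-2-yl)pentyl]oxy}silane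
Product: 22 tert-butyl{[(4S)-4-{(5S,6S)-5-[3-(tert-butyldimethylsilyloxy)prop-1-en-2-yl]-4,4-dimethoxy-6-(methoxymethoxy)-2-methylcyclohex-1-en-1-yl}pentyl]oxy}diphenylsilane, via alkenyllithium 20 (not isolated), via boronate complex 21 (not isolated)
Conditions: MeLi, THF, −78 to −40 °C; 19, −78 °C; I2, THF/MeOH, −78 °C; NaOMe, MeOH, −78 to 23 °C; Na2S2O3 aq
Reagents that add atoms: none
Why: Tin–lithium exchange gives alkenyllithium 20, held by chelation to the methoxymethyl ether. Zweifel olefination then proceeds through boronate complex 21, iodonium formation, 1,2-shift of the secondary alkyl group with retention at C1′, and methoxide-induced elimination of boron and iodide, which re-forms the ring double bond.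

**Step 13**
Reactants: 22 tert-butyl{[(4S)-4-{(5S,6S)-5-[3-(tert-butyldimethylsilyloxy)prop-1-en-2-yl]-4,4-dimethoxy-6-(methoxymethoxy)-2-methylcyclohex-1-en-1-yl}pentyl]oxy}diphenylsilane
Product: 23 (5S,6S)-6-[3-(tert-butyldimethylsilyloxy)prop-1-en-2-yl]-4-[(2S)-5-(tert-butyldiphenylsilyloxy)pentan-2-yl]-5-(methoxymethoxy)-3-methylcyclohex-3-en-1-one
Conditions: pyridinium p-toluenesulfonate (0.2 equiv), acetone/H2O 10:1, 23 °C
Reagents that add atoms: water, O
Why: Acid-catalysed hydrolysis of a dialkyl ketone dimethyl ketal is much faster than cleavage of the silyl and methoxymethyl ethers. The weak acid and neutral work-up are meant to keep the β,γ-double bond out of conjugation and C6 from epimerising, and 23 is reduced without storage.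

**Step 14**
Reactants: 23 (5S,6S)-6-[3-(tert-butyldimethylsilyloxy)prop-1-en-2-yl]-4-[(2S)-5-(tert-butyldiphenylsilyloxy)pentan-2-yl]-5-(methoxymethoxy)-3-methylcyclohex-3-en-1-one
Product: 24 (1R,5S,6R)-6-[3-(tert-butyldimethylsilyloxy)prop-1-en-2-yl]-4-[(2S)-5-(tert-butyldiphenylsilyloxy)pentan-2-yl]-5-(methoxymethoxy)-3-methylcyclohex-3-en-1-ol
Conditions: LiBH(s-Bu)3, THF, −78 °C; NH4Cl aq
Reagents that add atoms: none
Why: The hindered borohydride should attack the ketone from the face opposite the adjacent C6 alkenyl substituent (equatorial attack on the conformer with that group equatorial), placing the new hydroxyl cis to it and setting C1 (C7a of the target). Reduction at −78 °C should outpace enolisation.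

**Step 15**
Reactants: 24 (1R,5S,6R)-6-[3-(tert-butyldimethylsilyloxy)prop-1-en-2-yl]-4-[(2S)-5-(tert-butyldiphenylsilyloxy)pentan-2-yl]-5-(methoxymethoxy)-3-methylcyclohex-3-en-1-ol
Product: 25 (1R,5S,6R)-4-[(2S)-5-(tert-butyldiphenylsilyloxy)pentan-2-yl]-6-(3-hydroxyprop-1-en-2-yl)-5-(methoxymethoxy)-3-methylcyclohex-3-en-1-ol
Conditions: camphorsulfonic acid (0.1 equiv), MeOH/CH2Cl2 1:1, 0 °C
Reagents that add atoms: none
Why: Acid-catalysed methanolysis removes the primary allylic tert-butyldimethylsilyl ether far faster than the tert-butyldiphenylsilyl ether, and the methoxymethyl ether is inert under these conditions.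

**Step 16**
Reactants: 25 (1R,5S,6R)-4-[(2S)-5-(tert-butyldiphenylsilyloxy)pentan-2-yl]-6-(3-hydroxyprop-1-en-2-yl)-5-(methoxymethoxy)-3-methylcyclohex-3-en-1-ol
Product: 28 (3aR,4S,7aR)-5-[(2S)-5-(tert-butyldiphenylsilyloxy)pentan-2-yl]-4-(methoxymethoxy)-6-methyl-3-methylidene-3a,4,7,7a-tetrahydro-1-benzofuran-2(3H)-one, via hydroxy enal 26 (not isolated), via lactol 27 (not isolated)
Conditions: TEMPO (0.2 equiv), PhI(OAc)2 (2.5 equiv), CH2Cl2, 23 °C
Reagents that add atoms: none
Why: Oxoammonium oxidation is selective for the primary allylic alcohol. Enal 26 is trapped by the only free hydroxyl, the cis C1 hydroxyl, as lactol 27, which is oxidised on to the lactone (oxidative lactonisation of a 1,4-diol); the C4 oxygen is masked, so the trans-fused isomer cannot form.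

**Step 17**
Reactants: 28 (3aR,4S,7aR)-5-[(2S)-5-(tert-butyldiphenylsilyloxy)pentan-2-yl]-4-(methoxymethoxy)-6-methyl-3-methylidene-3a,4,7,7a-tetrahydro-1-benzofuran-2(3H)-one
Product: 29 (3aS,4S,7aR)-5-[(2S)-5-(tert-butyldiphenylsilyloxy)pentan-2-yl]-4-hydroxy-6-methyl-3-methylidene-3a,4,7,7a-tetrahydro-1-benzofuran-2(3H)-one
Conditions: Me2BBr, CH2Cl2, −78 °C; NaHCO3 aq
Reagents that add atoms: none
Why: The bromoborane cleaves the acetal at −78 °C by coordination to the terminal methoxy oxygen, and the bromomethyl ether is hydrolysed on work-up. Silyl ether, lactone and olefins are expected to survive, and no base is present that could trigger translactonisation (the change of the C3a descriptor is a priority change only).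

**Step 18**
Reactants: 29 (3aS,4S,7aR)-5-[(2S)-5-(tert-butyldiphenylsilyloxy)pentan-2-yl]-4-hydroxy-6-methyl-3-methylidene-3a,4,7,7a-tetrahydro-1-benzofuran-2(3H)-one; 30 (R)-2-methylbutanoic acid
Product: 31 (3aR,4S,7aR)-5-[(2S)-5-(tert-butyldiphenylsilyloxy)pentan-2-yl]-6-methyl-3-methylidene-2-oxo-2,3,3a,4,7,7a-hexahydro-1-benzofuran-4-yl (2R)-2-methylbutanoate
Conditions: N,N′-dicyclohexylcarbodiimide, 4-(dimethylamino)pyridine (cat.), CH2Cl2, 0 to 23 °C
Reagents that add atoms: none
Why: Steglich esterification of the secondary allylic alcohol. The carbodiimide protocol at low temperature is chosen to limit ketene formation and so epimerisation at C2 of the acyl group.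

**Step 19**
Reactants: 31 (3aR,4S,7aR)-5-[(2S)-5-(tert-butyldiphenylsilyloxy)pentan-2-yl]-6-methyl-3-methylidene-2-oxo-2,3,3a,4,7,7a-hexahydro-1-benzofuran-4-yl (2R)-2-methylbutanoate
Product: 32 (3aR,4S,7aR)-5-[(2S)-5-hydroxypentan-2-yl]-6-methyl-3-methylidene-2-oxo-2,3,3a,4,7,7a-hexahydro-1-benzofuran-4-yl (2R)-2-methylbutanoate
Conditions: HF·pyridine, pyridine/THF, 0 to 23 °C
Reagents that add atoms: none
Why: Fluoride-mediated cleavage of the silyl ether under buffered, non-basic conditions, which spare the conjugate acceptor, the ester and the lactone.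

## Compound list

1 | 4-methoxy-2-methylphenol | COc1ccc(O)c(C)c1 | starting material
2 | 4,4-dimethoxy-2-methylcyclohexa-2,5-dien-1-one | COC1(OC)C=CC(=O)C(C)=C1 | intermediate
3 | 2-bromoprop-2-en-1-ol | OCC(Br)=C | starting material
4 | [(2-bromoprop-2-en-1-yl)oxy](tert-butyl)dimethylsilane | C=C(Br)CO[Si](C)(C)C(C)(C)C | intermediate
5 | tert-butyldimethyl{[2-(4,4,5,5-tetramethyl-1,3,2-dioxaborolan-2-yl)prop-2-en-1-yl]oxy}silane | C=C(CO[Si](C)(C)C(C)(C)C)B1OC(C)(C)C(C)(C)O1 | intermediate
6 | (5R)-5-[3-(tert-butyldimethylsilyloxy)prop-1-en-2-yl]-4,4-dimethoxy-2-methylcyclohex-2-en-1-one | COC1(OC)C=C(C)C(=O)C[C@@H]1C(=C)CO[Si](C)(C)C(C)(C)C | intermediate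
7 | sodium enolate of 6 (O on C1, double bond C1=C6) | COC1(OC)C=C(C)C([O-])=C[C@@H]1C(=C)CO[Si](C)(C)C(C)(C)C.[Na+] | intermediate (not isolated)
8 | (5S,6S)-5-[3-(tert-butyldimethylsilyloxy)prop-1-en-2-yl]-6-hydroxy-4,4-dimethoxy-2-methylcyclohex-2-en-1-one | COC1(OC)C=C(C)C(=O)[C@@H](O)[C@@H]1C(=C)CO[Si](C)(C)C(C)(C)C | intermediate
9 | (5S,6S)-5-[3-(tert-butyldimethylsilyloxy)prop-1-en-2-yl]-4,4-dimethoxy-6-(methoxymethoxy)-2-methylcyclohex-2-en-1-one | COC1(OC)C=C(C)C(=O)[C@@H](OCOC)[C@@H]1C(=C)CO[Si](C)(C)C(C)(C)C | intermediate
10 | lithium enolate from conjugate reduction of 9 (O on C1, double bond C1=C2; tri-sec-butylborane adduct) | COC1(OC)CC(C)=C([O-])[C@@H](OCOC)[C@@H]1C(=C)CO[Si](C)(C)C(C)(C)C.[Li+] | intermediate (not isolated)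
11 | (5S,6S)-5-[3-(tert-butyldimethylsilyloxy)prop-1-en-2-yl]-4,4-dimethoxy-6-(methoxymethoxy)-2-methylcyclohex-1-en-1-yl trifluoromethanesulfonate | COC1(OC)CC(C)=C(OS(=O)(=O)C(F)(F)F)[C@@H](OCOC)[C@@H]1C(=C)CO[Si](C)(C)C(C)(C)C | intermediate
12 | {(5S,6S)-5-[3-(tert-butyldimethylsilyloxy)prop-1-en-2-yl]-4,4-dimethoxy-6-(methoxymethoxy)-2-methylcyclohex-1-en-1-yl}trimethylstannane | COC1(OC)CC(C)=C([Sn](C)(C)C)[C@@H](OCOC)[C@@H]1C(=C)CO[Si](C)(C)C(C)(C)C | intermediate
13 | prop-2-en-1-ol | C=CCO | starting material
14 | tert-butyl(diphenyl)(prop-2-en-1-yloxy)silane | C=CCO[Si](c1ccccc1)(c1ccccc1)C(C)(C)C | intermediate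
15 | tert-butyl(diphenyl)[3-(4,4,5,5-tetramethyl-1,3,2-dioxaborolan-2-yl)propoxy]silane | CC1(C)OB(CCCO[Si](c2ccccc2)(c2ccccc2)C(C)(C)C)OC1(C)C | intermediate
16 | ethyl 2,4,6-triisopropylbenzoate | CCOC(=O)c1c(C(C)C)cc(C(C)C)cc1C(C)C | starting material
17 | (R)-1-lithioethyl 2,4,6-triisopropylbenzoate (sparteine complex) | C[C@@H]([Li])OC(=O)c1c(C(C)C)cc(C(C)C)cc1C(C)C | intermediate (not isolated)
18 | lithium boronate complex from 17 and 15 | C[C@H](OC(=O)c1c(C(C)C)cc(C(C)C)cc1C(C)C)[B-]1(CCCO[Si](c2ccccc2)(c2ccccc2)C(C)(C)C)OC(C)(C)C(C)(C)O1.[Li+] | intermediate (not isolated)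
19 | tert-butyl(diphenyl){[(4S)-4-(4,4,5,5-tetramethyl-1,3,2-dioxaborolan-2-yl)pentyl]oxy}silane | C[C@@H](CCCO[Si](c1ccccc1)(c1ccccc1)C(C)(C)C)B1OC(C)(C)C(C)(C)O1 | intermediate
20 | alkenyllithium from 12 (Li in place of the trimethylstannyl group) | COC1(OC)CC(C)=C([Li])[C@@H](OCOC)[C@@H]1C(=C)CO[Si](C)(C)C(C)(C)C | intermediate (not isolated)
21 | lithium alkenyl(sec-alkyl)boronate complex from 20 and 19 | COC1(OC)CC(C)=C([B-]2(OC(C)(C)C(C)(C)O2)[C@@H](C)CCCO[Si](c3ccccc3)(c3ccccc3)C(C)(C)C)[C@@H](OCOC)[C@@H]1C(=C)CO[Si](C)(C)C(C)(C)C.[Li+] | intermediate (not isolated)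
22 | tert-butyl{[(4S)-4-{(5S,6S)-5-[3-(tert-butyldimethylsilyloxy)prop-1-en-2-yl]-4,4-dimethoxy-6-(methoxymethoxy)-2-methylcyclohex-1-en-1-yl}pentyl]oxy}diphenylsilane | COC1(OC)CC(C)=C([C@@H](C)CCCO[Si](c2ccccc2)(c2ccccc2)C(C)(C)C)[C@@H](OCOC)[C@@H]1C(=C)CO[Si](C)(C)C(C)(C)C | intermediate
23 | (5S,6S)-6-[3-(tert-butyldimethylsilyloxy)prop-1-en-2-yl]-4-[(2S)-5-(tert-butyldiphenylsilyloxy)pentan-2-yl]-5-(methoxymethoxy)-3-methylcyclohex-3-en-1-one | O=C1CC(C)=C([C@@H](C)CCCO[Si](c2ccccc2)(c2ccccc2)C(C)(C)C)[C@@H](OCOC)[C@@H]1C(=C)CO[Si](C)(C)C(C)(C)C | intermediate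
24 | (1R,5S,6R)-6-[3-(tert-butyldimethylsilyloxy)prop-1-en-2-yl]-4-[(2S)-5-(tert-butyldiphenylsilyloxy)pentan-2-yl]-5-(methoxymethoxy)-3-methylcyclohex-3-en-1-ol | O[C@@H]1CC(C)=C([C@@H](C)CCCO[Si](c2ccccc2)(c2ccccc2)C(C)(C)C)[C@@H](OCOC)[C@@H]1C(=C)CO[Si](C)(C)C(C)(C)C | intermediate
25 | (1R,5S,6R)-4-[(2S)-5-(tert-butyldiphenylsilyloxy)pentan-2-yl]-6-(3-hydroxyprop-1-en-2-yl)-5-(methoxymethoxy)-3-methylcyclohex-3-en-1-ol | O[C@@H]1CC(C)=C([C@@H](C)CCCO[Si](c2ccccc2)(c2ccccc2)C(C)(C)C)[C@@H](OCOC)[C@@H]1C(=C)CO | intermediate
26 | hydroxy enal from 25 (primary alcohol oxidised to the 2-substituted propenal) | O[C@@H]1CC(C)=C([C@@H](C)CCCO[Si](c2ccccc2)(c2ccccc2)C(C)(C)C)[C@@H](OCOC)[C@@H]1C(=C)C=O | intermediate (not isolated)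
27 | lactol of 26 (2-hydroxy analogue of 28, anomeric mixture) | C=C1C(O)O[C@@H]2CC(C)=C([C@@H](C)CCCO[Si](c3ccccc3)(c3ccccc3)C(C)(C)C)[C@@H](OCOC)[C@H]12 | intermediate (not isolated)
28 | (3aR,4S,7aR)-5-[(2S)-5-(tert-butyldiphenylsilyloxy)pentan-2-yl]-4-(methoxymethoxy)-6-methyl-3-methylidene-3a,4,7,7a-tetrahydro-1-benzofuran-2(3H)-one | C=C1C(=O)O[C@@H]2CC(C)=C([C@@H](C)CCCO[Si](c3ccccc3)(c3ccccc3)C(C)(C)C)[C@@H](OCOC)[C@H]12 | intermediate
29 | (3aS,4S,7aR)-5-[(2S)-5-(tert-butyldiphenylsilyloxy)pentan-2-yl]-4-hydroxy-6-methyl-3-methylidene-3a,4,7,7a-tetrahydro-1-benzofuran-2(3H)-one | C=C1C(=O)O[C@@H]2CC(C)=C([C@@H](C)CCCO[Si](c3ccccc3)(c3ccccc3)C(C)(C)C)[C@@H](O)[C@H]12 | intermediate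
30 | (R)-2-methylbutanoic acid | OC(=O)[C@H](C)CC | starting material
31 | (3aR,4S,7aR)-5-[(2S)-5-(tert-butyldiphenylsilyloxy)pentan-2-yl]-6-methyl-3-methylidene-2-oxo-2,3,3a,4,7,7a-hexahydro-1-benzofuran-4-yl (2R)-2-methylbutanoate | C=C1C(=O)O[C@@H]2CC(C)=C([C@@H](C)CCCO[Si](c3ccccc3)(c3ccccc3)C(C)(C)C)[C@@H](OC(=O)[C@H](C)CC)[C@H]12 | intermediate
32 | (3aR,4S,7aR)-5-[(2S)-5-hydroxypentan-2-yl]-6-methyl-3-methylidene-2-oxo-2,3,3a,4,7,7a-hexahydro-1-benzofuran-4-yl (2R)-2-methylbutanoate | C=C1C(=O)O[C@@H]2CC(C)=C([C@@H](C)CCCO)[C@@H](OC(=O)[C@H](C)CC)[C@H]12 | target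

## Step count and least certain steps

Total step count: 19. Longest linear sequence: 15 steps (steps 2, 3, 4, 5, 6, 7, 8, 12, 13, 14, 15, 16, 17, 18, 19).

**Step 4 (key step).** The most likely failure is slow transfer of the α-branched, allylically oxygenated alkenyl group from boron to rhodium. Protodeboronation of 5, or loss of the silyloxy group from the alkenylrhodium species by β-oxygen elimination, could then outrun insertion. A second concern is incomplete discrimination of the enone faces at a β-carbon next to the quaternary ketal centre. The fallback keeps the bond construction but no longer carries the C2 oxygen through the catalytic step; it addresses the reactivity problem, not the face selectivity. It sets out from 2, which under the same catalyst takes up the simple 2-propenyl group from commercial isopropenylboronic acid pinacol ester to give the isopropenyl enone F1. Ene-type allylic chlorination of the isopropenyl group (Ca(OCl)2, CO2, CH2Cl2/H2O) should give the allylic chloride F2. Displacement with KOAc in DMF should give the acetate F3, and methanolysis (K2CO3, MeOH) the allylic alcohol F4. Silylation as in step 2 brings the sequence back to the route at 6.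

**Step 7.** Hydride may be delivered to the carbonyl carbon instead of the β-carbon, which is neopentyl-like next to the ketal, and O-sulfonylation of the hindered, borane-complexed enolate may be slow, so that protonation wins on work-up. The fallback changes the reductant class and the way the enolate is made. It sets out from 9: catalytic [(Ph3P)CuH]6 with PhMe2SiH in toluene, which is 1,4-selective with hindered enones, should give the dimethylphenylsilyl enol ether F5. MeLi in THF releases the borane-free lithium enolate 10, which is triflated with PhNTf2, rejoining the route at 11.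

**Step 12.** The boronate complex 21 may form incompletely from the doubly flanked alkenyllithium 20 and the α-branched ester 19, with loss of 20 to protonation or direct iodination. The fallback replaces the boron ate shift by a stereoretentive palladium-catalysed C(sp2)–C(sp3) cross-coupling. It sets out from 12, which with I2 in CH2Cl2 at 0 °C gives the alkenyl iodide F6. The enantiomeric boronate F7 (step 11 run with (−)-sparteine) is oxidised with NaBO3 to the (R)-alcohol F8 and converted with inversion (I2, PPh3, imidazole) into the (S)-iodide F9. Iodine–lithium exchange with t-BuLi at −100 °C and immediate transmetalation with Me3SiCH2ZnBr·LiBr should give, with retention, the mixed dialkylzinc F10. F10 is coupled with F6 under Pd(OAc)2 and a dialkylbiarylphosphine, also with retention, rejoining the route at 22.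

**Step 14.** Facial selectivity may be poor, because the face opposite the C6 substituent is also the face that carries the C5 methoxymethoxy group when that group is pseudoaxial. Conjugation of the β,γ-double bond or β-elimination of the C5 alkoxy group could also compete if reduction is slow. The fallback sets the centre by SN2 inversion instead of hydride face selectivity. It sets out from 23: a small hydride (NaBH4, MeOH, −40 °C) is used, and the trans alcohol F11 obtained from it (or separated from the step 14 mixture) is inverted by Mitsunobu esterification (4-nitrobenzoic acid, PPh3, diisopropyl azodicarboxylate) to the cis 4-nitrobenzoate F12. Methanolysis (K2CO3, MeOH) returns the sequence to the route at 24.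

## Further compounds

F1 | step 4 | (5R)-4,4-dimethoxy-2-methyl-5-(prop-1-en-2-yl)cyclohex-2-en-1-one | COC1(OC)C=C(C)C(=O)C[C@@H]1C(C)=C
F2 | step 4 | (5R)-5-(3-chloroprop-1-en-2-yl)-4,4-dimethoxy-2-methylcyclohex-2-en-1-one | COC1(OC)C=C(C)C(=O)C[C@@H]1C(=C)CCl
F3 | step 4 | 2-[(1R)-6,6-dimethoxy-4-methyl-3-oxocyclohex-4-en-1-yl]prop-2-en-1-yl acetate | COC1(OC)C=C(C)C(=O)C[C@@H]1C(=C)COC(C)=O
F4 | step 4 | (5R)-5-(3-hydroxyprop-1-en-2-yl)-4,4-dimethoxy-2-methylcyclohex-2-en-1-one | COC1(OC)C=C(C)C(=O)C[C@@H]1C(=C)CO
F5 | step 7 | dimethylphenylsilyl enol ether of the 2,3-dihydro ketone from 9 (silyloxy on C1, double bond C1=C2) | COC1(OC)CC(C)=C(O[Si](C)(C)c2ccccc2)[C@@H](OCOC)[C@@H]1C(=C)CO[Si](C)(C)C(C)(C)C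
F6 | step 12 | alkenyl iodide corresponding to 12 (iodine in place of the trimethylstannyl group) | COC1(OC)CC(C)=C(I)[C@@H](OCOC)[C@@H]1C(=C)CO[Si](C)(C)C(C)(C)C
F7 | step 12 | tert-butyl(diphenyl){[(4R)-4-(4,4,5,5-tetramethyl-1,3,2-dioxaborolan-2-yl)pentyl]oxy}silane | C[C@H](CCCO[Si](c1ccccc1)(c1ccccc1)C(C)(C)C)B1OC(C)(C)C(C)(C)O1
F8 | step 12 | (2R)-5-(tert-butyldiphenylsilyloxy)pentan-2-ol | C[C@@H](O)CCCO[Si](c1ccccc1)(c1ccccc1)C(C)(C)C
F9 | step 12 | tert-butyl{[(4S)-4-iodopentyl]oxy}diphenylsilane | C[C@H](I)CCCO[Si](c1ccccc1)(c1ccccc1)C(C)(C)C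
F10 | step 12 | [(2S)-5-(tert-butyldiphenylsilyloxy)pentan-2-yl][(trimethylsilyl)methyl]zinc | C[C@H]([Zn]C[Si](C)(C)C)CCCO[Si](c1ccccc1)(c1ccccc1)C(C)(C)C
F11 | step 14 | C1 epimer of 24 (hydroxyl trans to the C6 alkenyl group) | O[C@H]1CC(C)=C([C@@H](C)CCCO[Si](c2ccccc2)(c2ccccc2)C(C)(C)C)[C@@H](OCOC)[C@@H]1C(=C)CO[Si](C)(C)C(C)(C)C
F12 | step 14 | 4-nitrobenzoate of 24 | O=C(O[C@@H]1CC(C)=C([C@@H](C)CCCO[Si](c2ccccc2)(c2ccccc2)C(C)(C)C)[C@@H](OCOC)[C@@H]1C(=C)CO[Si](C)(C)C(C)(C)C)c1ccc(cc1)[N+](=O)[O-]
A1 | alternative 1 | tert-butyldimethylsilyl ether of 32 (product of the ring-closing metathesis) | C=C1C(=O)O[C@@H]2CC(C)=C([C@@H](C)CCCO[Si](C)(C)C(C)(C)C)[C@@H](OC(=O)[C@H](C)CC)[C@H]12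
A2 | alternative 1 | monocyclic lactone diene with a 2-methylallyl group on C7a and a methylidene on C5 | C=C1C(=O)O[C@H](CC(C)=C)[C@@H]1[C@H](OC(=O)[C@H](C)CC)C(=C)[C@@H](C)CCCO[Si](C)(C)C(C)(C)C
A3 | alternative 2 | 4-hydroxy α-methylene lactone, primary acetate (product of the enzymatic hydroxylation) | C=C1C(=O)O[C@@H]2CC(C)=C([C@@H](C)CCCOC(C)=O)[C@@H](O)[C@H]12
A4 | alternative 2 | 4-deoxy α-methylene lactone, primary acetate | C=C1C(=O)O[C@@H]2CC(C)=C([C@@H](C)CCCOC(C)=O)C[C@H]12
A5 | alternative 3 | coupled tetrasubstituted cyclohexene (product of the boron ate union) | CC1=C([C@@H](C)CCCO[Si](c2ccccc2)(c2ccccc2)C(C)(C)C)[C@@H](OCOC)[C@H](CCO[Si](C)(C)C(C)(C)C)[C@H](O[Si](C)(C)C(C)(C)C)C1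
A6 | alternative 3 | C5 alkenyl iodide of the protected ring fragment | CC1=C(I)[C@@H](OCOC)[C@H](CCO[Si](C)(C)C(C)(C)C)[C@H](O[Si](C)(C)C(C)(C)C)C1
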